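The pitfall I nearly fell into was to read the runs at 4.00 min, where target stood at 16.8 %, 17.1 % and 17.2 % with reagent at 0.050 M, 0.10 M and 0.20 M, and to take reagent for harmless.

| flask | substrate | reagent | remark | time |
|---|---|---|---|---|
| Tuesday's | 0.050 M | 0.10 M | run made earlier |  |
| Sunday's | 0.050 M | 0.050 M | run made earlier |  |
| Friday's | 0.050 M | 0.20 M | run made earlier |  |
| Monday's | 0.025 M | 0.10 M | run made earlier |  |
| oak | 0.050 M | 0.100 M | everything together at the start | 20 min |
| larch | 0.050 M | 0.100 M (fed, over 12 min) | all else is in the flask from the start; the feed brings no volume worth counting | 20 min |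
| ash | 0.050 M (fed, over 12 min) | 0.100 M | all else is in the flask from the start; the feed brings no volume worth counting | 20 min |

| run | time / min | target / % | substrate / % |
|---|---|---|---|
| Tuesday's | 0.833 | 2.3 | 81.9 |
| Tuesday's | 2.50 | 9.1 | 55.1 |
| Tuesday's | 4.00 | 17.1 | 38.0 |
| Tuesday's | 6.00 | 28.1 | 23.9 |
| Tuesday's | 10.0 | 46.6 | 8.7 |
| Tuesday's | 12.0 | 54.7 | 5.8 |
| Sunday's | 2.00 | 6.8 | 61.8 |
| Sunday's | 4.00 | 16.8 | 38.5 |
| Sunday's | 6.00 | 28.5 | 23.4 |
| Sunday's | 8.00 | 39.5 | 14.6 |
| Sunday's | 10.0 | 48.7 | 9.0 |
| Sunday's | 12.0 | 57.4 | 5.9 |
| Friday's | 1.00 | 2.5 | 78.6 |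
| Friday's | 1.50 | 4.4 | 70.5 |
| Friday's | 2.50 | 8.6 | 55.0 |
| Friday's | 4.00 | 17.2 | 38.4 |
| Friday's | 8.00 | 35.7 | 14.0 |
| Friday's | 12.0 | 49.9 | 5.6 |
| Monday's | 1.00 | 2.6 | 78.3 |
| Monday's | 2.00 | 7.2 | 62.0 |
| Monday's | 3.00 | 11.9 | 49.1 |
| Monday's | 6.00 | 28.0 | 23.6 |
| Monday's | 12.0 | 54.7 | 5.6 |

(readings scatter by 0.3 percentage points)

- the analysis behind the earlier runs scatters by 0.3 percentage points, standard deviation
- candidate steps: substrate -> intermediate A; intermediate A -> target; intermediate A <-> intermediate B; reagent + intermediate A <-> intermediate C; intermediate B <-> intermediate D; target -> over-reaction product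

1. the flask with the highest amount of target, in percent of the substrate charged ("all alike" if they lie within 1.5 percentage points) (oak / larch / ash / all alike)
2. final target, as a percentage of the substrate charged, in oak
3. final target, as a percentage of the substrate charged, in larch
4. final target, as a percentage of the substrate charged, in ash

I ordered the lags as time constants. The first is the substrate's: Tuesday's decay gave a life of 4.21 min, and at 12.0 min Sunday and Friday read 5.9 % and 5.6 % of substrate against Tuesday's 5.8 %. The second is the hidden pool, whatever is neither substrate nor target: on Tuesday it held 39.5 % at that time and its late target slope gave a drain time of 9.75 min, longer than the life. The substrate fed last into ash has 8.00 min left, less than the two lags together.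

A third effect shows up in the late readings. Sunday's 57.4 % and Friday's 49.9 % at 12.0 min gave T = 0.500 /M, the reagent toll: the fraction of the substrate charged that is missing from target at that time, per molar of reagent present. I reckoned this correction for oak and larch. Oak repeats Tuesday's recipe, and the steady feed holds larch's mean reagent near 0.0500 M, so at 12.0 min larch should lead oak by 2.5 percentage points.

The forecast named larch, with oak 74 % (67 % to 79 %), larch 76 % (69 % to 81 %) and ash 59 % (55 % to 62 %), judging of ash that “late substrate has too little time”.

The flasks gave oak 72.6 %, larch 76.7 % and ash 58.8 %, so larch led as forecast.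

    substrate → intermediate A (k = 0.00401 /s)
    intermediate A → target (k = 0.0125 /s)
    intermediate A ⇌ intermediate B (K = 3.46, k = 0.148 /s)
    reagent + intermediate A ⇌ intermediate C (K = 99.1 /M, k = 0.0308 /M/s)
    intermediate B ⇌ intermediate D (K = 0.385, k = 0.00923 /s)
    target → over-reaction product (k = 1.20 × 10⁻⁵ /s)

Larch's lead over oak at 20 min was 4.1 points, and, set against the gap between oak's charge and larch's mean reagent of 0.0488 M over the first 12 min, T read 0.797 /M. As an estimate, that puts a flask like larch with 0.40 M of reagent, taking its mean as near 0.200 M, at 64.6 %, against a simulated 62.6 %. Larch's lead over ash, 18 points, stands on two ways back taken together, from intermediate B to intermediate A and from intermediate D to intermediate B: the run without the first leaves 0.36 points, and the run without the second 2.8 points.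

The earlier runs and the new flask are calculated on assumed constants; the scatter is artificial.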